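**Retrosynthetic overview**
- Last step: the C8 carbinol comes from the 6,8-dione by hydride delivery directed by the C7 hydroxyl.
- Ring B (pyran), key step: inverse-electron-demand hetero-Diels–Alder reaction of a ring-A 2-formyl enone (1-oxadiene O2=C1–C8a=C4a) with the silyl dienol ether of the side-chain methyl enone (C3, C4), then loss of silanol and methanol.
- Ring A: C7–C8 by acylation of the (S)-lactic acid dioxolanone enolate with 4-chloro-3-methoxybutenoyl chloride, then C5–C6 by vinylogous Dieckmann closure; C1 is added by aminomethylenation and hydrolysis.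
- Side chain: L-isoleucine (C4', C5'), chelation-controlled MeMgBr addition (C3'), cross-metathesis with methyl vinyl ketone (E-alkene).
- Ring order: ring A first, ring B second.

Assumption: acid 4 is bought (otherwise one LiOH hydrolysis of its commercial methyl ester); C1–C8a are the isochromene positions of the target, primed numbers the side chain.
Note: 8, 10 and 19 are drawn as one tautomer each; the R/S label of the quaternary carbon changes along the route only because the CIP ranking of its ring neighbours changes, not its geometry. The route is a proposal from first principles; steps 3, 4, 10 and 11 have no direct precedent on these substrates.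

**Step 1**
Reactants: 1 (S)-lactic acid; 2 pivalaldehyde
Product: 3 (2S,5S)-2-tert-butyl-5-methyl-1,3-dioxolan-4-one
Conditions: cat. TsOH·H2O, cat. H2SO4, pentane, reflux, Dean–Stark; crystallised from pentane/Et2O at −78 °C
Reagents that add atoms: none
Why: Acid-catalysed acetalisation (Seebach self-regeneration of stereocentres): the bought lactate stereocentre sets the new acetal carbon cis to the methyl group (2S,5S), and crystallisation removes the minor trans isomer.

**Step 2**
Reactants: 3 (2S,5S)-2-tert-butyl-5-methyl-1,3-dioxolan-4-one; 4 (2E)-4-chloro-3-methoxybut-2-enoic acid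
Product: 7 (2S,5R)-2-tert-butyl-5-[(2E)-4-chloro-3-methoxybut-2-enoyl]-5-methyl-1,3-dioxolan-4-one, via acid chloride 5 (not isolated), via lithium enolate 6 (not isolated)
Conditions: 4, (COCl)2, cat. DMF, CH2Cl2, 0 °C to rt, evaporated; 3, LiN(iPr)2, THF, −78 °C; enolate cannulated into 5 in THF, −78 °C
Reagents that add atoms: none
Why: Claisen-type C-acylation of the lithium ester enolate: the acyl group enters anti to the tert-butyl group, so it replaces the lactate hydrogen with retention and creates the quaternary carbon that becomes C7 (R in the target), while inverse addition keeps the product from protonating unreacted enolate.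

**Step 3**
Reactants: 7 (2S,5R)-2-tert-butyl-5-[(2E)-4-chloro-3-methoxybut-2-enoyl]-5-methyl-1,3-dioxolan-4-one
Product: 8 (6S)-4-chloro-5,6-dihydroxy-3-methoxy-6-methylcyclohexa-2,4-dien-1-one
Conditions: LiN(SiMe3)2 (2.2 equiv), THF, −78 to −20 °C; then 1 M HCl
Reagents that add atoms: none
Why: Vinylogous Dieckmann (Claisen) condensation: γ-deprotonation of the β-methoxy enone gives a dienolate whose chlorine-bearing carbon acylates the dioxolanone carbonyl in a six-membered closure with loss of pivalaldehyde, the quaternary centre is not enolisable, and the chlorine keeps the C6 and C8 sides different so tautomerism cannot racemise the product.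

**Step 4**
Reactants: 8 (6S)-4-chloro-5,6-dihydroxy-3-methoxy-6-methylcyclohexa-2,4-dien-1-one
Product: 10 (5S)-3-chloro-4,5-dihydroxy-2-methoxy-5-methyl-6-oxocyclohexa-1,3-diene-1-carbaldehyde, via enaminone 9 (not isolated)
Conditions: Me2NCH(OMe)2 (1.3 equiv), toluene, 0 °C to rt; then 1 M HCl, THF, 0 °C
Reagents that add atoms: N,N-dimethylformamide dimethyl acetal, COC(OC)N(C)C; water, O
Why: Aminomethylenation of the vinylogous acid with an amide acetal (Knoevenagel-type condensation) at C8a, the only unsubstituted nucleophilic ring carbon, then hydrolysis of the vinylogous amide, installs C1 at the aldehyde level and unveils the 2-formyl enone needed for the cycloaddition.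

**Step 5**
Reactants: 11 L-isoleucine
Product: 12 (2S,3S)-2-hydroxy-3-methylpentanoic acid
Conditions: NaNO2, 1 M H2SO4, H2O, 0 °C to rt
Reagents that add atoms: water, O
Why: Diazotisation of the α-amino acid goes with net retention (double inversion through the α-lactone), so C4' and C5' are both bought with L-isoleucine.

**Step 6**
Reactants: 12 (2S,3S)-2-hydroxy-3-methylpentanoic acid
Product: 13 (2S,3S)-2-hydroxy-N-methoxy-N,3-dimethylpentanamide
Conditions: MeNH(OMe)·HCl, EDC·HCl, HOBt, N-methylmorpholine, CH2Cl2, 0 °C to rt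
Reagents that add atoms: N,O-dimethylhydroxylamine hydrochloride, CNOC.Cl
Why: Carbodiimide amide coupling gives the Weinreb amide, the hindered secondary hydroxyl not competing with the amine.

**Step 7**
Reactants: 13 (2S,3S)-2-hydroxy-N-methoxy-N,3-dimethylpentanamide
Product: 14 (4S,5S)-4-hydroxy-5-methylhept-1-en-3-one
Conditions: CH2=CHMgBr (3 equiv), THF, −78 to 0 °C; poured into cold 1 M HCl
Reagents that add atoms: vinylmagnesium bromide, C=C[Mg]Br
Why: Weinreb ketone synthesis: one equivalent deprotonates the hydroxyl, the next adds once to a stable chelated tetrahedral intermediate that collapses to the α'-hydroxy enone only on the acidic quench, which also protonates the released amine and stops its aza-Michael addition.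

**Step 8**
Reactants: 14 (4S,5S)-4-hydroxy-5-methylhept-1-en-3-one
Product: 15 (3R,4S,5S)-3,5-dimethylhept-1-ene-3,4-diol
Conditions: MeMgBr (3 equiv), THF/Et2O, −78 °C; aq. NH4Cl
Reagents that add atoms: methylmagnesium bromide, C[Mg]Br
Why: Chelation-controlled (Cram cyclic model) 1,2-Grignard addition: magnesium alkoxide and ketone oxygen form a five-membered chelate and methyl adds from the face of the small hydrogen, anti to the sec-butyl group, setting C3' as R under control of the isoleucine-derived C4'.

**Step 9**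
Reactants: 15 (3R,4S,5S)-3,5-dimethylhept-1-ene-3,4-diol; 16 methyl vinyl ketone
Product: 17 (3E,5R,6S,7S)-5,6-dihydroxy-5,7-dimethylnon-3-en-2-one
Conditions: 16 (4 equiv), second-generation Hoveyda–Grubbs catalyst (H2IMes)Cl2Ru=CH(C6H4-2-OiPr) (5 mol %), CH2Cl2, 40 °C
Reagents that add atoms: none
Why: Olefin cross-metathesis of the monosubstituted allylic-alcohol olefin with the enone gives the thermodynamically favoured E-enone with loss of ethylene, the stereocentres being remote from the reacting carbons.

**Step 10**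
Reactants: 10 (5S)-3-chloro-4,5-dihydroxy-2-methoxy-5-methyl-6-oxocyclohexa-1,3-diene-1-carbaldehyde; 17 (3E,5R,6S,7S)-5,6-dihydroxy-5,7-dimethylnon-3-en-2-one
Product: 21 (7R)-5-chloro-3-[(1E,3R,4S,5S)-3,4-dihydroxy-3,5-dimethylhept-1-en-1-yl]-7-hydroxy-7-methyl-6H-isochromene-6,8(7H)-dione, via silyl dienol ether 18 (not isolated), via silylated oxadiene 19 (not isolated), via cycloadduct 20 (not isolated)
Conditions: 17, Me3SiOTf (3.5 equiv), Et3N (5 equiv), CH2Cl2, −78 to 0 °C, pentane extraction; 10, MeC(OSiMe3)=NSiMe3 (1.2 equiv), toluene, rt; add 18 (1.3 equiv), 80 °C; then 1 M HCl, THF, rt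
Reagents that add atoms: none
Why: Inverse-electron-demand hetero-Diels–Alder reaction: the 2-formyl enone of 19 (a 1-oxadiene of the 3-formylchromone type, activated by the C8 carbonyl) adds the terminal silyl enol ether of 18 with its CH2 bonding to C4a and the formyl oxygen to the silyloxy carbon, which fixes the ring-B regiochemistry, and acid then eliminates Me3SiOH and MeOH and cleaves the silyl ethers without forming or touching a stereocentre.

**Step 11**
Reactants: 21 (7R)-5-chloro-3-[(1E,3R,4S,5S)-3,4-dihydroxy-3,5-dimethylhept-1-en-1-yl]-7-hydroxy-7-methyl-6H-isochromene-6,8(7H)-dione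
Product: 22 (7R,8S)-5-chloro-3-[(1E,3R,4S,5S)-3,4-dihydroxy-3,5-dimethylhept-1-en-1-yl]-7,8-dihydroxy-7-methyl-7,8-dihydro-6H-isochromen-6-one (CNP0133971.5)
Conditions: Me4NBH(OAc)3 (5 equiv), MeCN/AcOH 1:1, −30 to 0 °C
Reagents that add atoms: none
Why: Hydroxyl-directed reduction (Evans–Saksena type): the C7 hydroxyl exchanges onto boron and delivers hydride to the adjacent C8 ketone from its own face, giving the trans-7,8-diol (8S), while the C6 carbonyl, a pyrylium-enolate-like doubly vinylogous ester, is not reduced.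

**Compound list**
1 | (S)-lactic acid | C[C@H](O)C(=O)O | starting material
2 | pivalaldehyde | CC(C)(C)C=O | starting material
3 | (2S,5S)-2-tert-butyl-5-methyl-1,3-dioxolan-4-one | C[C@@H]1O[C@H](C(C)(C)C)OC1=O | intermediate
4 | (2E)-4-chloro-3-methoxybut-2-enoic acid | CO/C(CCl)=C/C(=O)O | starting material
5 | (2E)-4-chloro-3-methoxybut-2-enoyl chloride | CO/C(CCl)=C/C(=O)Cl | intermediate
6 | lithium (2S)-2-tert-butyl-5-methyl-1,3-dioxol-4-olate | CC1=C([O-])O[C@@H](C(C)(C)C)O1.[Li+] | intermediate
7 | (2S,5R)-2-tert-butyl-5-[(2E)-4-chloro-3-methoxybut-2-enoyl]-5-methyl-1,3-dioxolan-4-one | C[C@]1(C(=O)/C=C(/OC)CCl)O[C@H](C(C)(C)C)OC1=O | intermediate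
8 | (6S)-4-chloro-5,6-dihydroxy-3-methoxy-6-methylcyclohexa-2,4-dien-1-one | C[C@]1(O)C(O)=C(Cl)C(OC)=CC1=O | intermediate
9 | (2Z,6R)-4-chloro-2-[(dimethylamino)methylidene]-6-hydroxy-3-methoxy-6-methylcyclohex-3-ene-1,5-dione | CN(C)/C=C1\C(=O)[C@@](C)(O)C(=O)C(Cl)=C1OC | intermediate
10 | (5S)-3-chloro-4,5-dihydroxy-2-methoxy-5-methyl-6-oxocyclohexa-1,3-diene-1-carbaldehyde | O=CC1=C(OC)C(Cl)=C(O)[C@](C)(O)C1=O | intermediate
11 | L-isoleucine | CC[C@H](C)[C@H](N)C(=O)O | starting material
12 | (2S,3S)-2-hydroxy-3-methylpentanoic acid | CC[C@H](C)[C@H](O)C(=O)O | intermediate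
13 | (2S,3S)-2-hydroxy-N-methoxy-N,3-dimethylpentanamide | CC[C@H](C)[C@H](O)C(=O)N(C)OC | intermediate
14 | (4S,5S)-4-hydroxy-5-methylhept-1-en-3-one | CC[C@H](C)[C@H](O)C(=O)C=C | intermediate
15 | (3R,4S,5S)-3,5-dimethylhept-1-ene-3,4-diol | CC[C@H](C)[C@H](O)[C@](C)(O)C=C | intermediate
16 | methyl vinyl ketone | CC(=O)C=C | starting material
17 | (3E,5R,6S,7S)-5,6-dihydroxy-5,7-dimethylnon-3-en-2-one | CC[C@H](C)[C@H](O)[C@](C)(O)/C=C/C(C)=O | intermediate
18 | (3E,5R,6S,7S)-5,7-dimethyl-2,5,6-tris(trimethylsilyloxy)nona-1,3-diene | CC[C@H](C)[C@H](O[Si](C)(C)C)[C@](C)(O[Si](C)(C)C)/C=C/C(=C)O[Si](C)(C)C | intermediate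
19 | (5S)-3-chloro-5-hydroxy-2-methoxy-5-methyl-6-oxo-4-(trimethylsilyloxy)cyclohexa-1,3-diene-1-carbaldehyde | O=CC1=C(OC)C(Cl)=C(O[Si](C)(C)C)[C@](C)(O)C1=O | intermediate
20 | (7S)-5-chloro-7-hydroxy-4a-methoxy-7-methyl-3,6-bis(trimethylsilyloxy)-3-[(1E,3R,4S,5S)-3,5-dimethyl-3,4-bis(trimethylsilyloxy)hept-1-en-1-yl]-4,4a-dihydro-3H-isochromen-8(7H)-one (mixture at C3 and C4a) | CC[C@H](C)[C@H](O[Si](C)(C)C)[C@](C)(O[Si](C)(C)C)/C=C/C1(O[Si](C)(C)C)CC2(OC)C(Cl)=C(O[Si](C)(C)C)[C@](C)(O)C(=O)C2=CO1 | intermediate
21 | (7R)-5-chloro-3-[(1E,3R,4S,5S)-3,4-dihydroxy-3,5-dimethylhept-1-en-1-yl]-7-hydroxy-7-methyl-6H-isochromene-6,8(7H)-dione | CC[C@H](C)[C@H](O)[C@](C)(O)/C=C/C1=CC2=C(Cl)C(=O)[C@](C)(O)C(=O)C2=CO1 | intermediate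
22 | (7R,8S)-5-chloro-3-[(1E,3R,4S,5S)-3,4-dihydroxy-3,5-dimethylhept-1-en-1-yl]-7,8-dihydroxy-7-methyl-7,8-dihydro-6H-isochromen-6-one | CC[C@H](C)[C@H](O)[C@](C)(O)/C=C/C1=CC2=C(Cl)C(=O)[C@](C)(O)[C@@H](O)C2=CO1 | target

**Step count**
Total: 11 steps. Longest linear sequence: 7 steps (5, 6, 7, 8, 9, 10, 11 from L-isoleucine); the ring branch is 6 steps (1, 2, 3, 4, 10, 11).

**Steps most likely to fail**

Step 3. The dianionic product carries a tertiary alkoxide between two carbonyls and could undergo acyloin-type ring contraction, and the hindered lactone carbonyl may resist acylation.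

Step 10. The oxadiene terminus C4a is fully substituted and 10 is a tautomeric vinylogous acid, so the cycloaddition may be slow or take another tautomer. The fallback sets out from 9 (isolated after the first stage of step 4 instead of being hydrolysed) and 17, and comes back at 21. The lithium alkoxide of 9 is combined with the trilithio enolate of 17 (LiN(SiMe3)2, THF, −78 °C). Addition–elimination at C4a with loss of methoxide gives the enaminone diketone F1. In AcOH at 50 °C its dienol tautomer, a 1-oxatriene, closes by thermal oxa-6π electrocyclisation to the aminal F2, which loses Me2NH to give 21. The weak point of this variant is competing enolate attack at C1 of the enaminone.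

Step 11. The hydride may fail to discriminate C8 from C6 or may not be delivered from the C7-hydroxyl face.

**Further compounds**
F1 | step 10 | (6R)-4-chloro-2-[(Z)-(dimethylamino)methylidene]-3-[(3E,5R,6S,7S)-5,6-dihydroxy-5,7-dimethyl-2-oxonon-3-en-1-yl]-6-hydroxy-6-methylcyclohex-3-ene-1,5-dione | CC[C@H](C)[C@H](O)[C@](C)(O)/C=C/C(=O)CC1=C(Cl)C(=O)[C@](C)(O)C(=O)/C1=C\N(C)C
F2 | step 10 | (7S)-5-chloro-1-(dimethylamino)-3-[(1E,3R,4S,5S)-3,4-dihydroxy-3,5-dimethylhept-1-en-1-yl]-6,7-dihydroxy-7-methyl-1H-isochromen-8(7H)-one (both C1 epimers) | CC[C@H](C)[C@H](O)[C@](C)(O)/C=C/C1=CC2=C(C(=O)[C@@](C)(O)C(O)=C2Cl)C(N(C)C)O1
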